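## Retrosynthetic overview

1. Bought building blocks: Corey lactone diol 1 (C8, C9, C11, C12), (R)-butane-1,3-diol 2 (C19), (S)-epichlorohydrin 3 (C15), phosphonium salt 4 (C1–C5).
2. Target ⇐ desilylation and C9 oxidation of a 9α-hydroxy acid ⇐ Z-selective Wittig reaction (C5=C6) of a lactol with the ylide of 4.
3. Lactol ⇐ Corey-type lactone carrying the whole saturated ω-chain ⇐ key C13–C14 bond: blue-light iridium/nickel deoxygenative coupling of the primary alcohol of 1 with a terminal epoxide (C14–C20).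
4. Epoxide ⇐ copper-catalysed opening of 3 by the Grignard reagent of silylated (R)-4-bromobutan-2-ol (from 2), then ring closure.
5. Rings: no carbocycle is built (the cyclopentane comes in 1); the oxirane is formed in step 2 and opened in step 3; the lactone is opened in step 6.

Assumption: prostaglandin numbering (C1 to C20) is used for positions, and compounds 1–4 are taken as purchased.

## Route

Step 1
Reactants: 2 (R)-butane-1,3-diol
Product: 6 (R)-[(4-bromobutan-2-yl)oxy](tert-butyl)dimethylsilane, via (R)-4-bromobutan-2-ol 5 (not isolated)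
Conditions: PPh3 (1.05 equiv), CBr4 (1.05 equiv), CH2Cl2, 0 °C; then imidazole (2.5 equiv), TBSCl (1.2 equiv), 25 °C (one pot)
Reagents that add atoms: carbon tetrabromide BrC(Br)(Br)Br; tert-butyldimethylsilyl chloride CC(C)(C)[Si](C)(C)Cl
Why: Appel bromination takes the primary hydroxyl of the 1,3-diol much faster than the secondary one, so the purchased R carbinol (C19) is untouched and is then silylated in the same pot (Corey silylation).

Step 2
Reactants: 6 (R)-[(4-bromobutan-2-yl)oxy](tert-butyl)dimethylsilane; 3 (S)-epichlorohydrin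
Product: 9 tert-butyldimethyl{[(2R)-5-[(2S)-oxiran-2-yl]pentan-2-yl]oxy}silane, via Grignard reagent 7 (not isolated), via chlorohydrin magnesium alkoxide 8 (not isolated)
Conditions: Mg, THF, 40 °C; then CuI (5 mol%), 3, −40 → 0 °C; then aq NaOH, 25 °C
Reagents that add atoms: none
Why: Copper-catalysed Grignard opening of the oxirane of 3 at its unsubstituted carbon (faster than direct chloride displacement) followed by intramolecular Williamson closure of the chlorohydrin moves the oxirane without touching the stereocentre, so the purchased S centre of 3 becomes C15.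

Step 3
Reactants: 1 (3aR,4S,5R,6aS)-5-hydroxy-4-(hydroxymethyl)hexahydro-2H-cyclopenta[b]furan-2-one (1.5 equiv); 9 tert-butyldimethyl{[(2R)-5-[(2S)-oxiran-2-yl]pentan-2-yl]oxy}silane (1.0 equiv)
Product: 12 (3aR,4R,5R,6aS)-4-[(3S,7R)-7-[(tert-butyldimethylsilyl)oxy]-3-hydroxyoctyl]-5-hydroxyhexahydro-2H-cyclopenta[b]furan-2-one, via benzoxazoline adduct 10 (not isolated), via iodohydrin 11 (not isolated)
Conditions: 1, 5,7-di-tert-butyl-3-phenylbenzoxazolium tetrafluoroborate (1.4 equiv), pyridine (3 equiv), MeCN–MTBE, 25 °C, 20 min; then 9, Bu4NI (0.5 equiv), [Ir(ppy)2(dtbbpy)]PF6 (2 mol%), NiI2 (10 mol%), 4,4′-di-tert-butyl-2,2′-bipyridine (12 mol%), DMA, 450 nm LEDs, 25 °C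
Reagents that add atoms: none
Why: Proposed new method: a redox- and proton-neutral deoxygenative alkyl–alkyl coupling in which the benzoxazolium adduct 10 (formed preferentially at the unhindered primary hydroxyl of 1) is oxidised by the excited iridium photocatalyst and fragments by β-scission to the C13 radical and a benzoxazolone, while pyridinium iodide reversibly opens epoxide 9 at its terminal carbon to iodohydrin 11, which adds oxidatively to zerovalent nickel; capture of the C13 radical gives a dialkyl trivalent nickel species that reductively eliminates the C13–C14 bond, the reduced photocatalyst returns monovalent nickel to the zerovalent state and the proton lost from 10 is the one consumed in opening 9, so C12 and C15 are never reacting centres and keep their purchased configuration; the closest known reactions are the metallaphotoredox deoxygenative C(sp3)–C(sp3) coupling of benzoxazolium-activated alcohols with alkyl bromides and the nickel-catalysed cross-electrophile coupling of epoxides with aryl halides through iodohydrins formed in situ.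

Step 4
Reactants: 12 (3aR,4R,5R,6aS)-4-[(3S,7R)-7-[(tert-butyldimethylsilyl)oxy]-3-hydroxyoctyl]-5-hydroxyhexahydro-2H-cyclopenta[b]furan-2-one
Product: 13 (3aR,4R,5R,6aS)-4-[(3S,7R)-3,7-bis[(tert-butyldimethylsilyl)oxy]octyl]-5-[(tert-butyldimethylsilyl)oxy]hexahydro-2H-cyclopenta[b]furan-2-one
Conditions: TBSOTf (2.6 equiv), 2,6-lutidine, CH2Cl2, −78 → 0 °C
Reagents that add atoms: tert-butyldimethylsilyl triflate CC(C)(C)[Si](C)(C)OS(=O)(=O)C(F)(F)F
Why: Silyl triflate/lutidine silylation of the two secondary hydroxyls (C11, C15) is fast at low temperature, leaves the lactone alone and touches no stereocentre.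

Step 5
Reactants: 13 (3aR,4R,5R,6aS)-4-[(3S,7R)-3,7-bis[(tert-butyldimethylsilyl)oxy]octyl]-5-[(tert-butyldimethylsilyl)oxy]hexahydro-2H-cyclopenta[b]furan-2-one
Product: 14 (3aR,4R,5R,6aS)-4-[(3S,7R)-3,7-bis[(tert-butyldimethylsilyl)oxy]octyl]-5-[(tert-butyldimethylsilyl)oxy]hexahydro-2H-cyclopenta[b]furan-2-ol (anomer mixture)
Conditions: i-Bu2AlH (1.2 equiv), CH2Cl2, −78 °C; then H2O
Reagents that add atoms: none
Why: Partial reduction of the γ-lactone by i-Bu2AlH at −78 °C stops at the stable aluminium hemiacetal and gives the lactol, with silyl ethers inert.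

Step 6
Reactants: 14 the lactol of step 5; 4 (4-carboxybutyl)triphenylphosphonium bromide (3 equiv)
Product: 16 (Z)-7-[(1R,2R,3R,5S)-2-[(3S,7R)-3,7-bis[(tert-butyldimethylsilyl)oxy]octyl]-3-[(tert-butyldimethylsilyl)oxy]-5-hydroxycyclopentyl]hept-5-enoic acid, via phosphorus ylide 15 (not isolated)
Conditions: 4, KOtBu (6 equiv), THF, 0 °C; then 14, −15 → 0 °C; aq KHSO4 to pH 4
Reagents that add atoms: none
Why: Wittig olefination of the open hydroxy-aldehyde form of the lactol with the non-stabilised potassium ylide gives the 5Z olefin under kinetic control and frees the 9-hydroxyl, and the low temperature suppresses silyl migration from O11 to O9.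

Step 7
Reactants: 16 the 9-hydroxy acid of step 6
Product: 17 (Z)-7-[(1R,2R,3R)-2-[(3S,7R)-3,7-bis[(tert-butyldimethylsilyl)oxy]octyl]-3-[(tert-butyldimethylsilyl)oxy]-5-oxocyclopentyl]hept-5-enoic acid
Conditions: Dess–Martin periodinane (1.3 equiv), CH2Cl2, 0 → 25 °C
Reagents that add atoms: none
Why: Dess–Martin oxidation converts the only free hydroxyl (C9) into the ketone under near-neutral conditions that tolerate the acid, the Z-olefin and the silyl ethers and do not epimerise C8.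

Step 8
Reactants: 17 the tris-silyl keto acid of step 7
Product: 18 (Z)-7-[(1R,2R,3R)-3-hydroxy-2-[(3S,7R)-3,7-dihydroxyoctyl]-5-oxocyclopentyl]hept-5-enoic acid
Conditions: HF·pyridine, MeCN, 0 °C
Reagents that add atoms: none
Why: Fluoride-driven cleavage of the three silyl ethers with HF·pyridine is mild enough that the β-hydroxy ketone does not dehydrate and C8 does not epimerise.

## Compound list

1 | (3aR,4S,5R,6aS)-5-hydroxy-4-(hydroxymethyl)hexahydro-2H-cyclopenta[b]furan-2-one (Corey lactone diol) | OC[C@H]1[C@H](O)C[C@@H]2OC(=O)C[C@H]12 | starting material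
2 | (R)-butane-1,3-diol | C[C@@H](O)CCO | starting material
3 | (S)-epichlorohydrin, (S)-2-(chloromethyl)oxirane | ClC[C@@H]1CO1 | starting material
4 | (4-carboxybutyl)triphenylphosphonium bromide | OC(=O)CCCC[P+](c1ccccc1)(c1ccccc1)c1ccccc1.[Br-] | starting material
5 | (R)-4-bromobutan-2-ol | C[C@@H](O)CCBr | intermediate
6 | (R)-[(4-bromobutan-2-yl)oxy](tert-butyl)dimethylsilane | C[C@@H](O[Si](C)(C)C(C)(C)C)CCBr | intermediate
7 | (R)-{3-[(tert-butyldimethylsilyl)oxy]butyl}magnesium bromide | C[C@@H](O[Si](C)(C)C(C)(C)C)CC[Mg]Br | intermediate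
8 | bromomagnesium (2S,6R)-6-[(tert-butyldimethylsilyl)oxy]-1-chloroheptan-2-olate | C[C@@H](O[Si](C)(C)C(C)(C)C)CCC[C@H](O[Mg]Br)CCl | intermediate
9 | tert-butyldimethyl{[(2R)-5-[(2S)-oxiran-2-yl]pentan-2-yl]oxy}silane | C[C@@H](O[Si](C)(C)C(C)(C)C)CCC[C@H]1CO1 | intermediate
10 | (3aR,4S,5R,6aS)-4-{[(5,7-di-tert-butyl-3-phenyl-2,3-dihydro-1,3-benzoxazol-2-yl)oxy]methyl}-5-hydroxyhexahydro-2H-cyclopenta[b]furan-2-one (acetal carbon unassigned) | O(C3Oc4c(C(C)(C)C)cc(C(C)(C)C)cc4N3c5ccccc5)C[C@H]1[C@H](O)C[C@@H]2OC(=O)C[C@H]12 | intermediate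
11 | (2S,6R)-6-[(tert-butyldimethylsilyl)oxy]-1-iodoheptan-2-ol | C[C@@H](O[Si](C)(C)C(C)(C)C)CCC[C@H](O)CI | intermediate
12 | (3aR,4R,5R,6aS)-4-[(3S,7R)-7-[(tert-butyldimethylsilyl)oxy]-3-hydroxyoctyl]-5-hydroxyhexahydro-2H-cyclopenta[b]furan-2-one | C[C@@H](O[Si](C)(C)C(C)(C)C)CCC[C@H](O)CC[C@H]1[C@H](O)C[C@@H]2OC(=O)C[C@H]12 | intermediate
13 | (3aR,4R,5R,6aS)-4-[(3S,7R)-3,7-bis[(tert-butyldimethylsilyl)oxy]octyl]-5-[(tert-butyldimethylsilyl)oxy]hexahydro-2H-cyclopenta[b]furan-2-one | C[C@@H](O[Si](C)(C)C(C)(C)C)CCC[C@H](O[Si](C)(C)C(C)(C)C)CC[C@H]1[C@H](O[Si](C)(C)C(C)(C)C)C[C@@H]2OC(=O)C[C@H]12 | intermediate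
14 | (3aR,4R,5R,6aS)-4-[(3S,7R)-3,7-bis[(tert-butyldimethylsilyl)oxy]octyl]-5-[(tert-butyldimethylsilyl)oxy]hexahydro-2H-cyclopenta[b]furan-2-ol (anomer mixture) | C[C@@H](O[Si](C)(C)C(C)(C)C)CCC[C@H](O[Si](C)(C)C(C)(C)C)CC[C@H]1[C@H](O[Si](C)(C)C(C)(C)C)C[C@@H]2OC(O)C[C@H]12 | intermediate
15 | potassium 5-(triphenyl-λ5-phosphanylidene)pentanoate | [K+].[O-]C(=O)CCCC=P(c1ccccc1)(c1ccccc1)c1ccccc1 | intermediate
16 | (Z)-7-[(1R,2R,3R,5S)-2-[(3S,7R)-3,7-bis[(tert-butyldimethylsilyl)oxy]octyl]-3-[(tert-butyldimethylsilyl)oxy]-5-hydroxycyclopentyl]hept-5-enoic acid | C[C@@H](O[Si](C)(C)C(C)(C)C)CCC[C@H](O[Si](C)(C)C(C)(C)C)CC[C@H]1[C@H](O[Si](C)(C)C(C)(C)C)C[C@H](O)[C@@H]1C/C=C\CCCC(=O)O | intermediate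
17 | (Z)-7-[(1R,2R,3R)-2-[(3S,7R)-3,7-bis[(tert-butyldimethylsilyl)oxy]octyl]-3-[(tert-butyldimethylsilyl)oxy]-5-oxocyclopentyl]hept-5-enoic acid | C[C@@H](O[Si](C)(C)C(C)(C)C)CCC[C@H](O[Si](C)(C)C(C)(C)C)CC[C@H]1[C@H](O[Si](C)(C)C(C)(C)C)CC(=O)[C@@H]1C/C=C\CCCC(=O)O | intermediate
18 | (Z)-7-[(1R,2R,3R)-3-hydroxy-2-[(3S,7R)-3,7-dihydroxyoctyl]-5-oxocyclopentyl]hept-5-enoic acid | C[C@@H](O)CCC[C@H](O)CC[C@H]1[C@H](O)CC(=O)[C@@H]1C/C=C\CCCC(=O)O | target

## Step count and risks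

Total step count: 8. Longest linear sequence: 8 steps (2 → 6 → 9 → 12 → 13 → 14 → 16 → 17 → 18); 1, 3 and 4 enter as purchased.

Steps most likely to fail:

**Step 3 (the proposed new coupling).** Risks are incomplete primary-over-secondary selectivity in the activation of 1, homocoupling or reduction of the iodohydrin, and β-hydroxide loss from the alkylnickel. The fallback uses only known chemistry, sets out from 1 and 9 and comes back at 13. Compound 1 is bis-silylated (TBSCl, imidazole, DMF) to the bis-silyl lactone F1. The primary silyl ether is cleaved selectively (HF·pyridine, pyridine, THF, 0 °C) to the 11-O-silyl alcohol F2, and Dess–Martin oxidation gives the Corey aldehyde silyl ether F3. In parallel 9 is opened at its terminal carbon with 1-phenyl-1H-tetrazole-5-thiol (Et3N, MeOH) to the hydroxy sulfide F4, silylated (TBSOTf, 2,6-lutidine) to the bis-silyl sulfide F5 and oxidised ((NH4)6Mo7O24, H2O2, EtOH) to the tetrazolyl sulfone F6. Julia–Kocienski olefination of F6 (KN(SiMe3)2, DME, −60 °C) with F3 gives the C13=C14 alkene F7. Hydrogenation (H2, Pd on carbon, EtOAc) then gives 13.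

**Step 6 (Wittig).** The C9 alkoxide is cis to the C11 silyl ether, so silyl migration from O11 to O9 can compete and would lead to the wrong ketone in step 7. The fallback sets out from 12 and comes back at 18. Both free hydroxyls of 12 are protected as tetrahydropyranyl ethers (3,4-dihydro-2H-pyran, pyridinium p-toluenesulfonate, CH2Cl2) to give the bis-tetrahydropyranyl lactone F8. Reduction (i-Bu2AlH, −78 °C) gives the lactol F9. Wittig reaction with ylide 15 gives the 9-hydroxy acid F10, in which no silyl group sits next to the C9 alkoxide. Dess–Martin oxidation gives the keto acid F11, and aqueous HF in MeCN removes both acetals and the C19 silyl ether to give 18.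

**Step 8 (desilylation of a β-hydroxy ketone).** The risk is dehydration to the cyclopentenone or C8 epimerisation while three secondary silyl ethers are removed. The fallback sets out from 16 and comes back at 18. Bu4NF in THF removes all silyl groups at the 9-hydroxy stage, where no β-hydroxy ketone exists, to give the tetrahydroxy acid F12. Me3SiNEt2 in acetone at −45 °C silylates the 11-, 15- and 19-hydroxyls and the acid but leaves the hindered 9α-hydroxyl, giving the tris(trimethylsilyl) ether trimethylsilyl ester F13. Collins oxidation (CrO3(pyridine)2, CH2Cl2) gives the ketone F14, and AcOH in aqueous MeOH at 25 °C cleaves the trimethylsilyl groups to give 18.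

## Further compounds

F1 | step 3 | (3aR,4S,5R,6aS)-5-[(tert-butyldimethylsilyl)oxy]-4-{[(tert-butyldimethylsilyl)oxy]methyl}hexahydro-2H-cyclopenta[b]furan-2-one | CC(C)(C)[Si](C)(C)OC[C@H]1[C@H](O[Si](C)(C)C(C)(C)C)C[C@@H]2OC(=O)C[C@H]12
F2 | step 3 | (3aR,4S,5R,6aS)-5-[(tert-butyldimethylsilyl)oxy]-4-(hydroxymethyl)hexahydro-2H-cyclopenta[b]furan-2-one | OC[C@H]1[C@H](O[Si](C)(C)C(C)(C)C)C[C@@H]2OC(=O)C[C@H]12
F3 | step 3 | (3aR,4R,5R,6aS)-5-[(tert-butyldimethylsilyl)oxy]-2-oxohexahydro-2H-cyclopenta[b]furan-4-carbaldehyde | O=C[C@H]1[C@H](O[Si](C)(C)C(C)(C)C)C[C@@H]2OC(=O)C[C@H]12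
F4 | step 3 | (2S,6R)-6-[(tert-butyldimethylsilyl)oxy]-1-[(1-phenyl-1H-tetrazol-5-yl)sulfanyl]heptan-2-ol | C[C@@H](O[Si](C)(C)C(C)(C)C)CCC[C@H](O)CSc1nnnn1-c1ccccc1
F5 | step 3 | 5-{[(2S,6R)-2,6-bis[(tert-butyldimethylsilyl)oxy]heptyl]sulfanyl}-1-phenyl-1H-tetrazole | C[C@@H](O[Si](C)(C)C(C)(C)C)CCC[C@H](O[Si](C)(C)C(C)(C)C)CSc1nnnn1-c1ccccc1
F6 | step 3 | 5-{[(2S,6R)-2,6-bis[(tert-butyldimethylsilyl)oxy]heptyl]sulfonyl}-1-phenyl-1H-tetrazole | C[C@@H](O[Si](C)(C)C(C)(C)C)CCC[C@H](O[Si](C)(C)C(C)(C)C)CS(=O)(=O)c1nnnn1-c1ccccc1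
F7 | step 3 | (3aR,4R,5R,6aS)-4-[(1E,3S,7R)-3,7-bis[(tert-butyldimethylsilyl)oxy]oct-1-en-1-yl]-5-[(tert-butyldimethylsilyl)oxy]hexahydro-2H-cyclopenta[b]furan-2-one | C[C@@H](O[Si](C)(C)C(C)(C)C)CCC[C@H](O[Si](C)(C)C(C)(C)C)/C=C/[C@H]1[C@H](O[Si](C)(C)C(C)(C)C)C[C@@H]2OC(=O)C[C@H]12
F8 | step 6 | (3aR,4R,5R,6aS)-4-[(3S,7R)-7-[(tert-butyldimethylsilyl)oxy]-3-(oxan-2-yloxy)octyl]-5-(oxan-2-yloxy)hexahydro-2H-cyclopenta[b]furan-2-one (mixture at the acetal carbons) | C[C@@H](O[Si](C)(C)C(C)(C)C)CCC[C@H](OC3CCCCO3)CC[C@H]1[C@H](OC4CCCCO4)C[C@@H]2OC(=O)C[C@H]12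
F9 | step 6 | (3aR,4R,5R,6aS)-4-[(3S,7R)-7-[(tert-butyldimethylsilyl)oxy]-3-(oxan-2-yloxy)octyl]-5-(oxan-2-yloxy)hexahydro-2H-cyclopenta[b]furan-2-ol (mixture at the acetal and anomeric carbons) | C[C@@H](O[Si](C)(C)C(C)(C)C)CCC[C@H](OC3CCCCO3)CC[C@H]1[C@H](OC4CCCCO4)C[C@@H]2OC(O)C[C@H]12
F10 | step 6 | (Z)-7-[(1R,2R,3R,5S)-2-[(3S,7R)-7-[(tert-butyldimethylsilyl)oxy]-3-(oxan-2-yloxy)octyl]-5-hydroxy-3-(oxan-2-yloxy)cyclopentyl]hept-5-enoic acid | C[C@@H](O[Si](C)(C)C(C)(C)C)CCC[C@H](OC3CCCCO3)CC[C@H]1[C@H](OC4CCCCO4)C[C@H](O)[C@@H]1C/C=C\CCCC(=O)O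
F11 | step 6 | (Z)-7-[(1R,2R,3R)-2-[(3S,7R)-7-[(tert-butyldimethylsilyl)oxy]-3-(oxan-2-yloxy)octyl]-3-(oxan-2-yloxy)-5-oxocyclopentyl]hept-5-enoic acid | C[C@@H](O[Si](C)(C)C(C)(C)C)CCC[C@H](OC3CCCCO3)CC[C@H]1[C@H](OC4CCCCO4)CC(=O)[C@@H]1C/C=C\CCCC(=O)O
F12 | step 8 | (Z)-7-[(1R,2R,3R,5S)-3,5-dihydroxy-2-[(3S,7R)-3,7-dihydroxyoctyl]cyclopentyl]hept-5-enoic acid | C[C@@H](O)CCC[C@H](O)CC[C@H]1[C@H](O)C[C@H](O)[C@@H]1C/C=C\CCCC(=O)O
F13 | step 8 | trimethylsilyl (Z)-7-[(1R,2R,3R,5S)-2-[(3S,7R)-3,7-bis[(trimethylsilyl)oxy]octyl]-5-hydroxy-3-[(trimethylsilyl)oxy]cyclopentyl]hept-5-enoate | C[C@@H](O[Si](C)(C)C)CCC[C@H](O[Si](C)(C)C)CC[C@H]1[C@H](O[Si](C)(C)C)C[C@H](O)[C@@H]1C/C=C\CCCC(=O)O[Si](C)(C)C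
F14 | step 8 | trimethylsilyl (Z)-7-[(1R,2R,3R)-2-[(3S,7R)-3,7-bis[(trimethylsilyl)oxy]octyl]-5-oxo-3-[(trimethylsilyl)oxy]cyclopentyl]hept-5-enoate | C[C@@H](O[Si](C)(C)C)CCC[C@H](O[Si](C)(C)C)CC[C@H]1[C@H](O[Si](C)(C)C)CC(=O)[C@@H]1C/C=C\CCCC(=O)O[Si](C)(C)C
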